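The slowness of the north-west run set my problem: at 6.00 d its free monomer still stood at 63.8 % of the charge, and I had to decide what initiator to charge next.

| setting | north-west | south | flask |
|---|---|---|---|
| free monomer | 0.20 M (fed, over 15 h) | 0.20 M (fed, over 15 h) | 0.20 M (fed, over 15 h) |
| initiator | 0.10 mM | 0.40 mM | 0.20 mM |
| remark | run made earlier; the fed solution adds 0.50 times the starting volume | run made earlier; the fed solution adds 0.50 times the starting volume | the fed solution adds 0.50 times the starting volume |
| time |  |  | 10 d |

| run | time / d | monomer in chains / % | free monomer / % |
|---|---|---|---|
| north-west | 0.500 | 3.9 | 78.4 |
| north-west | 1.04 | 9.8 | 89.1 |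
| north-west | 2.50 | 20.5 | 78.0 |
| north-west | 6.00 | 35.3 | 63.8 |
| south | 0.833 | 13.5 | 87.7 |
| south | 2.00 | 31.3 | 67.9 |
| south | 4.00 | 51.0 | 49.8 |
| south | 6.00 | 56.9 | 39.6 |

(scatter of a reading: 1 percentage point)

- amounts are per litre of the starting volume; all of the dose is in the solution fed
- the average divides the monomer in chains by the number of chains, living and dead together; two radicals that join make one chain
- the earlier runs do not show the number of chains; that part of a forecast is a guess
- percentages count the whole charge, also what has not yet gone in

- average number of monomer units in a chain (living and dead chains, two that joined counted as one) at 10 d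
- part of the free monomer that has reacted at 10 d

Both feeds had ended by 6.00 d, so I compared the runs there. If free monomer is lost in proportion to itself at any given radical concentration (pseudo-first-order), then the measure of progress is X, the natural log of the charge over the free monomer left. X was 0.449 in the north-west run and 0.926 in the south run, which had 4.00 times the initiator. That gave a reading of 0.522 for n, the order in initiator, meaning the power to which X rises with the initiator charged, at equal time. I read a value near a half as the pattern of a growing radical made from initiator and lost in pairs, and I took the concentration of growing radical, which the readings do not show, to set the rate.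

So twice the north-west initiator promised 1.44 times its X. I charged 0.20 mM and reckoned on 52.5 % free monomer at 6.00 d, the reading to watch. Chain length could not be read from those runs.

For 10 d the forecast gave 54 % reacted and an average of 850 units, the latter a figure “which is largely a guess”.

The flask gave 54.2 % reacted and an average of 547 units at 10 d, from this scheme:

    free monomer + growing radical → monomer in chains + growing radical, rate k1*[growing radical]*[free monomer] (k = 1.00 × 10⁵ L mol⁻¹ min⁻¹)
    2 growing radical → dead chain (k = 3.20 × 10⁸ L mol⁻¹ s⁻¹)
    initiator → 2 initiating radical (k = 3.20 × 10⁻⁴ min⁻¹)
    free monomer + initiating radical → growing radical + monomer in chains (k = 1.10 × 10⁵ L mol⁻¹ s⁻¹)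

The reacted part agreed with the forecast, but the average came out lower. In this flask at 10.0 d dead chain stood at 1.32 × 10⁻⁴ M in a volume 1.50 times the starting one, which is 0.990 dead chains per initiator charged. The flask's X was 0.780. With n, a neighbouring flask, the same but charged with 1.2 × 10⁻⁴ M of initiator, should reach at the same time X of 0.598, or 45.0 % reacted. That neighbouring flask gave 45.3 %.

(All runs are simulated from invented constants; scatter was added.)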